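**Strategy.** Ring A is disconnected at C3=C4 back to a ring-rearrangement metathesis. In the target, C4 (on C4a), C1' (on C5) and N1 (on C8a) sit on one face of ring B, so C4 and C1' can be the two alkene carbons of a cis-fused cyclobutene in a bicyclo[4.2.0]oct-7-ene whose C2 carries the nitrogen endo. The precursor is this bicyclic secondary amine bearing an (R)-but-3-en-2-yl group on nitrogen, handled as its tosylate salt so that no carbamate has to be forced onto a di-sec-alkylamine. One ruthenium-catalysed operation opens the cyclobutene, closes ring A between C3 and C4 and leaves C1' as a vinyl group on C5.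

Key step: step 3

Remark: quinoline numbering is used for the core and C1'–C8' for the chain on C5; ketone 3 is racemic and only its (1R,6S) half is carried on; the CIP label of C5 changes from S to R at step 10 through a priority change, not a change of geometry.

**Route**

Step 1
Reactants: 1 cyclohex-2-en-1-one; 2 acetylene
Product: 3 rac-(1R,6S)-bicyclo[4.2.0]oct-7-en-2-one (cis-fused)
Conditions: hν (medium-pressure Hg lamp, Pyrex filter), acetylene-saturated THF, –70 °C, stopped before full conversion
Reagents that add atoms: none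
Why: Enone–alkyne [2+2] photocycloaddition through the enone triplet builds the cyclobutene; a four-membered ring can only be cis-fused to the cyclohexanone, which sets the future C4a/C5 relationship (as a racemate), and low temperature with partial conversion limits secondary photoreactions of the β,γ-unsaturated ketone.

Step 2
Reactants: 3 rac-(1R,6S)-bicyclo[4.2.0]oct-7-en-2-one; 4 (2R)-but-3-en-2-amine
Product: 6 (2R)-N-[(1R,2S,6S)-bicyclo[4.2.0]oct-7-en-2-yl]but-3-en-2-amine, via ketimine 5 (not isolated)
Conditions: Ti(OiPr)4, THF, rt; then NaBH4, EtOH, –20 → 0 °C; aq. NH3 work-up; chromatography on Et3N-deactivated SiO2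
Reagents that add atoms: none
Why: Titanium-mediated reductive amination in which hydride should attack the C=N from the convex face, anti to the cyclobutene, so that nitrogen ends up endo (the future C8a); because 4 is a single enantiomer, the endo amines from the two enantiomers of 3 are diastereomers, and the (1R,2S,6S) one is isolated by chromatography (at most half of the material).

Step 3
Reactants: 6 (2R)-N-[(1R,2S,6S)-bicyclo[4.2.0]oct-7-en-2-yl]but-3-en-2-amine
Product: 8 (2R,4aR,5S,8aS)-5-ethenyl-2-methyl-1,2,4a,5,6,7,8,8a-octahydroquinolin-1-ium 4-methylbenzenesulfonate, via ammonium tosylate 7 (not isolated)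
Conditions: TsOH·H2O (1.05 equiv), CH2Cl2, rt; then second-generation Grubbs catalyst (H2IMes)(PCy3)Cl2Ru=CHPh (5 mol%), ethylene (1 atm), CH2Cl2 (0.02 M), 40 °C; ethyl vinyl ether quench; evaporation, trituration with Et2O
Reagents that add atoms: p-toluenesulfonic acid monohydrate, Cc1ccc(cc1)S(=O)(=O)O.O; ethylene, C=C
Why: Ring-rearrangement metathesis, i.e. ring-opening/ring-closing metathesis of a strained cycloalkene that carries a tethered terminal alkene, a known reaction class that also tolerates amines once they are fully protonated. The catalyst exchanges onto the N-butenyl terminus, the resulting alkylidene (carbon C3) adds [2+2] to the cyclobutene C4=C1', and cycloreversion of the ruthenacyclobutane forms C3=C4, releases the four-ring strain and leaves an alkylidene on C1' that ethylene caps as the vinyl group while regenerating Ru=CH2. Ring A (N1–C2–C3=C4–C4a–C8a) is thus closed in the six-membered mode; bonding C3 to C1' instead would give a bridged seven-membered ring, which is slower and, since ethylene keeps all steps reversible, also thermodynamically disfavoured. No stereocentre is formed: C2 is that of 4, and C4a, C5 and C8a are those of 6, so the cis C4/C1' relationship of the cyclobutene reappears as the cis C4a–C4/C5–C1' relationship of the product. The selectivity needed is for the strained alkene over intermolecular metathesis; strain release, high dilution and the ethylene atmosphere secure it, and if ethylene opens the cyclobutene first the triene formed converges on the same product by ring-closing metathesis. The slight excess of TsOH keeps nitrogen protonated and off ruthenium.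

Step 4
Reactants: 8 (2R,4aR,5S,8aS)-5-ethenyl-2-methyl-1,2,4a,5,6,7,8,8a-octahydroquinolin-1-ium 4-methylbenzenesulfonate
Product: 9 tert-butyl (2R,4aR,5S,8aS)-5-ethenyl-2-methyl-4a,5,6,7,8,8a-hexahydroquinoline-1(2H)-carboxylate
Conditions: Boc2O, Et3N, THF, 50 °C
Reagents that add atoms: di-tert-butyl dicarbonate, CC(C)(C)OC(=O)OC(=O)OC(C)(C)C
Why: Carbamate formation at the ring nitrogen freed by Et3N; this cis-2,8a-disubstituted piperidine nitrogen is hindered but far more accessible than that of acyclic 6, and the Boc group is needed from here on to remove the basicity of nitrogen and to steer the hydroboration.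

Step 5
Reactants: 9 tert-butyl (2R,4aR,5S,8aS)-5-ethenyl-2-methyl-4a,5,6,7,8,8a-hexahydroquinoline-1(2H)-carboxylate
Product: 11 tert-butyl (2R,3S,4aR,5S,8aS)-3-hydroxy-5-(2-hydroxyethyl)-2-methyloctahydroquinoline-1(2H)-carboxylate, via bis-alkylborane 10 (not isolated)
Conditions: BH3·THF (3 equiv), THF, 0 °C → rt; then NaOH (3 M aq.), H2O2 (30% aq.), 0 °C → rt
Reagents that add atoms: hydrogen peroxide, OO
Why: Hydroboration–oxidation of both alkenes: the vinyl group gives the primary C2' alcohol (anti-Markovnikov), while the ring alkene should take boron at C3, the carbon nearer the electron-withdrawing carbamate nitrogen (the usual proximal preference for allylic heteroatom substituents), from the convex face opposite the pseudo-axial C2 methyl and the C4a–C5 bond, so that syn addition and oxidation with retention give the (3S)-alcohol trans to the methyl group.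

Step 6
Reactants: 11 tert-butyl (2R,3S,4aR,5S,8aS)-3-hydroxy-5-(2-hydroxyethyl)-2-methyloctahydroquinoline-1(2H)-carboxylate
Product: 12 tert-butyl (2R,3S,4aR,5S,8aS)-3-hydroxy-2-methyl-5-(2-oxoethyl)octahydroquinoline-1(2H)-carboxylate
Conditions: TEMPO (10 mol%), PhI(OAc)2 (1.1 equiv), CH2Cl2, rt
Reagents that add atoms: none
Why: Oxoammonium (TEMPO) oxidation is strongly selective for the unhindered primary alcohol over the hindered secondary C3 alcohol and stops at the aldehyde without water; no lactol can intervene because O3 and the C5 chain lie on opposite faces of the bicycle.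

Step 7
Reactants: 13 (2R)-2-propyloxirane [(R)-1,2-epoxypentane]; 14 methyltriphenylphosphonium bromide
Product: 17 [(3R)-3-hydroxyhexyl]triphenylphosphonium bromide, via methylenetriphenylphosphorane 15 (not isolated), via γ-oxido betaine 16 (not isolated)
Conditions: n-BuLi, THF, 0 °C; then 13, 0 °C → rt; then HBr (48% aq.), 0 °C
Reagents that add atoms: hydrogen bromide, Br
Why: Alkylation of the nonstabilised ylide by the epoxide (SN2 at the unsubstituted carbon, assisted by the LiBr formed) gives the γ-oxido phosphonium betaine, in equilibrium with its oxaphospholane, which HBr protonates to the hydroxyalkylphosphonium salt; the carbinol centre is not touched, so the (R) configuration of the future C5' is retained.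

Step 8
Reactants: 17 [(3R)-3-hydroxyhexyl]triphenylphosphonium bromide
Product: 18 [(3R)-3-(tert-butyldimethylsilyloxy)hexyl]triphenylphosphonium bromide
Conditions: TBSCl, imidazole, DMF, rt; aq. NaBr wash
Reagents that add atoms: tert-butyldimethylsilyl chloride, CC(C)(C)[Si](C)(C)Cl
Why: Standard silylation of the secondary alcohol; the TBS ether masks O5' through ylide formation, hydrogenation and esterification, so that C3–OH is later the only free hydroxyl, and it is cleaved by acid at the end.

Step 9
Reactants: 12 tert-butyl (2R,3S,4aR,5S,8aS)-3-hydroxy-2-methyl-5-(2-oxoethyl)octahydroquinoline-1(2H)-carboxylate; 18 [(3R)-3-(tert-butyldimethylsilyloxy)hexyl]triphenylphosphonium bromide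
Product: 20 tert-butyl (2R,3S,4aR,5S,8aS)-5-[(2Z,5R)-5-(tert-butyldimethylsilyloxy)oct-2-en-1-yl]-3-hydroxy-2-methyloctahydroquinoline-1(2H)-carboxylate, via phosphonium ylide 19 (not isolated)
Conditions: 18 (2.5 equiv), NaN(SiMe3)2 (2.4 equiv), THF, 0 °C; then 12, –78 °C → rt
Reagents that add atoms: none
Why: Wittig olefination with a nonstabilised ylide forms C2'=C3' (mainly Z, which is irrelevant because the alkene is hydrogenated next); the excess ylide absorbs the free C3 hydroxyl proton, and the silyloxy group is too remote from the ylide carbon to be eliminated.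

Step 10
Reactants: 20 tert-butyl (2R,3S,4aR,5S,8aS)-5-[(2Z,5R)-5-(tert-butyldimethylsilyloxy)oct-2-en-1-yl]-3-hydroxy-2-methyloctahydroquinoline-1(2H)-carboxylate
Product: 21 tert-butyl (2R,3S,4aR,5R,8aS)-5-[(5R)-5-(tert-butyldimethylsilyloxy)octyl]-3-hydroxy-2-methyloctahydroquinoline-1(2H)-carboxylate
Conditions: H2 (1 atm), Pd/C (10 wt% palladium on carbon), EtOAc, rt
Reagents that add atoms: none
Why: Heterogeneous catalytic hydrogenation saturates the only alkene; the Boc group, the TBS ether and all stereocentres are inert under these neutral conditions.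

Step 11
Reactants: 21 tert-butyl (2R,3S,4aR,5R,8aS)-5-[(5R)-5-(tert-butyldimethylsilyloxy)octyl]-3-hydroxy-2-methyloctahydroquinoline-1(2H)-carboxylate; 22 (2E)-oct-2-enoic acid
Product: 24 tert-butyl (2R,3S,4aR,5R,8aS)-5-[(5R)-5-(tert-butyldimethylsilyloxy)octyl]-2-methyl-3-[(2E)-oct-2-enoyloxy]octahydroquinoline-1(2H)-carboxylate, via mixed anhydride 23 (not isolated)
Conditions: 22, 2,4,6-trichlorobenzoyl chloride, Et3N, toluene, rt; then 21, DMAP, toluene, rt → 40 °C
Reagents that add atoms: none
Why: Yamaguchi esterification: C3–OH is the only free hydroxyl, and the preformed aroyl mixed anhydride with DMAP should acylate this hindered secondary alcohol with retention at C3 while keeping the (E)-alkene in conjugation.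

Step 12
Reactants: 24 tert-butyl (2R,3S,4aR,5R,8aS)-5-[(5R)-5-(tert-butyldimethylsilyloxy)octyl]-2-methyl-3-[(2E)-oct-2-enoyloxy]octahydroquinoline-1(2H)-carboxylate
Product: 25 (2R,3S,4aR,5R,8aS)-5-[(5R)-5-hydroxyoctyl]-2-methyldecahydroquinolin-3-yl (2E)-oct-2-enoate
Conditions: CF3CO2H/CH2Cl2/H2O (10:10:1), 0 °C → rt; then aq. NaHCO3
Reagents that add atoms: none
Why: Acidolysis removes the Boc group and hydrolyses the secondary TBS ether in one operation; the enoate ester should survive aqueous acid at room temperature, and O→N acyl transfer in the free base would need a bridged intermediate across ring A.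

**Compound list**

1 | cyclohex-2-en-1-one | O=C1C=CCCC1 | starting material
2 | acetylene (ethyne) | C#C | starting material
3 | rac-(1R,6S)-bicyclo[4.2.0]oct-7-en-2-one (cis-fused racemate, one enantiomer drawn) | O=C1CCC[C@H]2C=C[C@@H]12 | intermediate
4 | (2R)-but-3-en-2-amine | C=C[C@@H](C)N | starting material
5 | N-[(2R)-but-3-en-2-yl]bicyclo[4.2.0]oct-7-en-2-imine, pair of cis-fused diastereomers (1R,6S drawn) | C=C[C@@H](C)N=C1CCC[C@H]2C=C[C@@H]12 | intermediate (not isolated)
6 | (2R)-N-[(1R,2S,6S)-bicyclo[4.2.0]oct-7-en-2-yl]but-3-en-2-amine | C=C[C@@H](C)N[C@H]1CCC[C@H]2C=C[C@@H]12 | intermediate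
7 | (2R)-N-[(1R,2S,6S)-bicyclo[4.2.0]oct-7-en-2-yl]but-3-en-2-aminium 4-methylbenzenesulfonate | C=C[C@@H](C)[NH2+][C@H]1CCC[C@H]2C=C[C@@H]12.Cc1ccc(cc1)S(=O)(=O)[O-] | intermediate (not isolated)
8 | (2R,4aR,5S,8aS)-5-ethenyl-2-methyl-1,2,4a,5,6,7,8,8a-octahydroquinolin-1-ium 4-methylbenzenesulfonate | C1=C[C@@H]2[C@H](C=C)CCC[C@@H]2[NH2+][C@@H]1C.Cc1ccc(cc1)S(=O)(=O)[O-] | intermediate
9 | tert-butyl (2R,4aR,5S,8aS)-5-ethenyl-2-methyl-4a,5,6,7,8,8a-hexahydroquinoline-1(2H)-carboxylate | C1=C[C@@H]2[C@H](C=C)CCC[C@@H]2N(C(=O)OC(C)(C)C)[C@@H]1C | intermediate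
10 | bis-alkylborane of 9 (boron on C3 and C2'; drawn as the bis-BH2 adduct) | B[C@H]1C[C@@H]2[C@H](CCB)CCC[C@@H]2N(C(=O)OC(C)(C)C)[C@@H]1C | intermediate (not isolated)
11 | tert-butyl (2R,3S,4aR,5S,8aS)-3-hydroxy-5-(2-hydroxyethyl)-2-methyloctahydroquinoline-1(2H)-carboxylate | O[C@H]1C[C@@H]2[C@H](CCO)CCC[C@@H]2N(C(=O)OC(C)(C)C)[C@@H]1C | intermediate
12 | tert-butyl (2R,3S,4aR,5S,8aS)-3-hydroxy-2-methyl-5-(2-oxoethyl)octahydroquinoline-1(2H)-carboxylate | O[C@H]1C[C@@H]2[C@H](CC=O)CCC[C@@H]2N(C(=O)OC(C)(C)C)[C@@H]1C | intermediate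
13 | (2R)-2-propyloxirane [(R)-1,2-epoxypentane] | CCC[C@@H]1CO1 | starting material
14 | methyltriphenylphosphonium bromide | C[P+](c1ccccc1)(c1ccccc1)c1ccccc1.[Br-] | starting material
15 | methylenetriphenylphosphorane | C=P(c1ccccc1)(c1ccccc1)c1ccccc1 | intermediate (not isolated)
16 | (3R)-1-(triphenylphosphonio)hexan-3-olate (γ-oxido betaine, in equilibrium with its oxaphospholane) | CCC[C@@H]([O-])CC[P+](c1ccccc1)(c1ccccc1)c1ccccc1 | intermediate (not isolated)
17 | [(3R)-3-hydroxyhexyl]triphenylphosphonium bromide | CCC[C@@H](O)CC[P+](c1ccccc1)(c1ccccc1)c1ccccc1.[Br-] | intermediate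
18 | [(3R)-3-(tert-butyldimethylsilyloxy)hexyl]triphenylphosphonium bromide | CCC[C@@H](O[Si](C)(C)C(C)(C)C)CC[P+](c1ccccc1)(c1ccccc1)c1ccccc1.[Br-] | intermediate
19 | [(3R)-3-(tert-butyldimethylsilyloxy)hexylidene]triphenylphosphorane | CCC[C@@H](O[Si](C)(C)C(C)(C)C)CC=P(c1ccccc1)(c1ccccc1)c1ccccc1 | intermediate (not isolated)
20 | tert-butyl (2R,3S,4aR,5S,8aS)-5-[(2Z,5R)-5-(tert-butyldimethylsilyloxy)oct-2-en-1-yl]-3-hydroxy-2-methyloctahydroquinoline-1(2H)-carboxylate | O[C@H]1C[C@@H]2[C@H](C/C=C\C[C@H](O[Si](C)(C)C(C)(C)C)CCC)CCC[C@@H]2N(C(=O)OC(C)(C)C)[C@@H]1C | intermediate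
21 | tert-butyl (2R,3S,4aR,5R,8aS)-5-[(5R)-5-(tert-butyldimethylsilyloxy)octyl]-3-hydroxy-2-methyloctahydroquinoline-1(2H)-carboxylate | O[C@H]1C[C@@H]2[C@H](CCCC[C@H](O[Si](C)(C)C(C)(C)C)CCC)CCC[C@@H]2N(C(=O)OC(C)(C)C)[C@@H]1C | intermediate
22 | (2E)-oct-2-enoic acid | CCCCC/C=C/C(=O)O | starting material
23 | (2E)-oct-2-enoic 2,4,6-trichlorobenzoic anhydride | CCCCC/C=C/C(=O)OC(=O)c1c(Cl)cc(Cl)cc1Cl | intermediate (not isolated)
24 | tert-butyl (2R,3S,4aR,5R,8aS)-5-[(5R)-5-(tert-butyldimethylsilyloxy)octyl]-2-methyl-3-[(2E)-oct-2-enoyloxy]octahydroquinoline-1(2H)-carboxylate | CCCCC/C=C/C(=O)O[C@H]1C[C@@H]2[C@H](CCCC[C@H](O[Si](C)(C)C(C)(C)C)CCC)CCC[C@@H]2N(C(=O)OC(C)(C)C)[C@@H]1C | intermediate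
25 | (2R,3S,4aR,5R,8aS)-5-[(5R)-5-hydroxyoctyl]-2-methyldecahydroquinolin-3-yl (2E)-oct-2-enoate | CCCCC/C=C/C(=O)O[C@H]1C[C@@H]2[C@H](CCCC[C@H](O)CCC)CCC[C@@H]2N[C@@H]1C | target

**Step count.** Total: 12 steps. Longest linear sequence: 10 steps (steps 1–6 and 9–12); steps 7 and 8 form the side-chain branch.

**Steps most likely to fail, with fallbacks**

Step 3 (key step). The catalyst may be deactivated if protonation does not fully shield the nitrogen, or the sequence may stall after ring opening without ring closure. The fallback masks nitrogen covalently before the metathesis. Starting from 6, forcing carbamoylation (neat Boc2O, 60 °C) should give tert-butyl N-[(2R)-but-3-en-2-yl]-N-[(1R,2S,6S)-bicyclo[4.2.0]oct-7-en-2-yl]carbamate F1. Its ring-rearrangement metathesis with the same catalyst under ethylene would deliver 9 directly, so the route is rejoined at 9 and step 4 is dropped.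

Step 5. Boron may not be delivered selectively to C3, with competing attack at C4 of the ring alkene. The fallback enforces the regiochemistry through an enecarbamate, starting from 9.
- 9-BBN in THF should hydroborate only the vinyl group, giving the B-alkyl-9-BBN adduct of 9 F2.
- NaOH/H2O2 then gives the 5-(2-hydroxyethyl) analogue of 9 with the ring alkene intact F3.
- RuHCl(CO)(PPh3)3 in hot toluene should move the ring double bond into conjugation with nitrogen, giving the C2=C3 enecarbamate, tert-butyl (4aR,5S,8aS)-5-(2-hydroxyethyl)-2-methyl-4a,5,6,7,8,8a-hexahydroquinoline-1(4H)-carboxylate F4.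
- BH3·THF adds to an enecarbamate with boron only at the β-carbon C3 and hydrogen at C2, both from the convex face, giving the C3-borane adduct of F4 F5.
- Oxidation returns diol 11, with the methyl group re-set trans to the hydroxyl and cis to C8, and the route continues at step 6.

Step 2. Hydride delivery may be insufficiently face-selective, or the two endo amines may not separate. The fallback resolves the bicycle before nitrogen is introduced, starting from 3.
- LiBH(sBu)3 in THF at –78 °C should give, by convex-face attack, racemic endo-bicyclo[4.2.0]oct-7-en-2-ol F6.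
- Lipase-mediated acetylation (Candida antarctica lipase B, vinyl acetate) is expected, from the usual preference of this enzyme for the (R)-carbinol, to give (1S,2R,6R)-bicyclo[4.2.0]oct-7-en-2-yl acetate F7 and to leave (1R,2S,6S)-bicyclo[4.2.0]oct-7-en-2-ol F8. Which enantiomer is acylated would have to be confirmed.
- Dess–Martin periodinane then gives enantiopure (1R,6S)-bicyclo[4.2.0]oct-7-en-2-one F9.
- Reductive amination of F9 with 4 as in step 2 (with the bulkier NaBH(OAc)3 if the face selectivity needs it) returns to 6, now from all of the ketone.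

Further compounds
F1 | step 3 | tert-butyl N-[(2R)-but-3-en-2-yl]-N-[(1R,2S,6S)-bicyclo[4.2.0]oct-7-en-2-yl]carbamate | C=C[C@@H](C)N(C(=O)OC(C)(C)C)[C@H]1CCC[C@H]2C=C[C@@H]12
F2 | step 5 | B-alkyl-9-BBN adduct of 9 (boron on C2', ring alkene intact) | C1=C[C@@H]2[C@H](CCB3C4CCCC3CCC4)CCC[C@@H]2N(C(=O)OC(C)(C)C)[C@@H]1C
F3 | step 5 | 5-(2-hydroxyethyl) analogue of 9 (ring alkene intact) | C1=C[C@@H]2[C@H](CCO)CCC[C@@H]2N(C(=O)OC(C)(C)C)[C@@H]1C
F4 | step 5 | tert-butyl (4aR,5S,8aS)-5-(2-hydroxyethyl)-2-methyl-4a,5,6,7,8,8a-hexahydroquinoline-1(4H)-carboxylate (C2=C3 enecarbamate) | CC1=CC[C@@H]2[C@H](CCO)CCC[C@@H]2N1C(=O)OC(C)(C)C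
F5 | step 5 | C3-borane adduct of F4 (drawn as the BH2 adduct, hydroxyl shown free) | B[C@H]1C[C@@H]2[C@H](CCO)CCC[C@@H]2N(C(=O)OC(C)(C)C)[C@@H]1C
F6 | step 2 | rac-(1R,2S,6S)-bicyclo[4.2.0]oct-7-en-2-ol (endo alcohol, racemate, one enantiomer drawn) | O[C@H]1CCC[C@H]2C=C[C@@H]12
F7 | step 2 | (1S,2R,6R)-bicyclo[4.2.0]oct-7-en-2-yl acetate | CC(=O)O[C@@H]1CCC[C@@H]2C=C[C@H]12
F8 | step 2 | (1R,2S,6S)-bicyclo[4.2.0]oct-7-en-2-ol (single enantiomer) | O[C@H]1CCC[C@H]2C=C[C@@H]12
F9 | step 2 | (1R,6S)-bicyclo[4.2.0]oct-7-en-2-one (single enantiomer) | O=C1CCC[C@H]2C=C[C@@H]12
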